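In a one-step world, where a first-order step carries substrate to target, the clock ignores the loading. So one chemist, taking each step of the beta run as first-order, expects this flask to peak at the time of the beta run's highest reading, which was 74.5% at 0.250 h.

| flask | solid substrate | coupling partner | remark | time |
|---|---|---|---|---|
| beta | 1.1 M | 0.90 equiv | run made earlier |  |
| flask | 2.3 M | 0.900 equiv |  | 6.0 h |

- beta (time / h: target / %): 0.100: 43.7; 0.250: 74.5; 0.500: 63.2; 1.00: 58.1; 2.50: 56.3; 5.00: 55.0

(standard deviation of a reading: 1 percentage point)

- in percentages every species weighs as the solid substrate in it: one side product counts as two
- for target the solid product is counted in
- as a solid, counted per litre of solution: solid substrate, solid product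
- steps under discussion: 2 dissolved substrate -> side product; dissolved substrate + coupling partner -> target; solid substrate <-> dissolved substrate; target <-> isomer of the product; solid product <-> target
- at the start none of the solid substrate is in solution

1. time up to 6.0 h at which target stands highest
2. the amount of target, in percent of the solid substrate charged, at that time

A second chemist reads the beta run as a fed reactor, in which substrate arrives through dissolution of the solid and coupling follows that supply. The first reading gives an average rate of target build-up over that first interval, r = 4.81 M/h. If r holds with more solid present, the clock scales with the charge of coupling partner, the limiting reagent. My own reckoning follows this view. The flask's feed time τ = 0.431 h, the coupling partner charged per litre divided by r, marks where the peak should stand. The same sum for the beta run gives 0.206 h, a little earlier than the time of its highest reading.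

The forecast takes the second side with a later time than my τ: 0.5 h and 75%. Its ground is that “dissolved substrate stays at saturation longer”.

The flask peaks at 0.424 h with 74.0%. The forecast's time stands later than this, while its height is within tolerance.

    2 dissolved substrate → side product (k = 0.109 /M/min)
    dissolved substrate + coupling partner → target (k = 3.86 /M/min)
    solid substrate ⇌ dissolved substrate, rate k3*(cs3 - [dissolved substrate]) while solid is left; crystals form when [dissolved substrate] > cs3 (solubility = 1.70 M, k = 0.0559 /min)
    target ⇌ isomer of the product (K = 0.630, k = 0.0247 /min)
    solid product ⇌ target, rate k5*(cs5 - [target]) while solid is left; crystals form when [target] > cs5 (solubility = 0.930 M, k = 0.337 /min)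

The peak time lies close to τ, and at that time the flask holds 0.663% of its coupling partner. The one-step view keeps the isomerisation of dissolved target, a first-order pair whose relaxation half-life by this step alone, 0.181 h, contains no concentration and is short against 6.0 h. Of the three simulated removals, taking that step away moves the flask's peak furthest, from 74.0% to 90.0%. In the neighbouring flask with 0.540 equiv of coupling partner, τ shortens to 0.258 h, and its peak is 44.6%.

(The readings are calculated from invented constants; noise was put on by code.)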